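**Plan**
- Retrosynthesis: the 26-membered lactone ring is opened at the C11–C12 single bond, then at the C1–O25 ester and the C25–C26 bond. This gives acid C1–C11, boronate C12–C25 and side-chain iodide C26–C36, which are cut further at C2=C3, C4=C5, C6–C7; C12–C13, C13–C14, C16–C17, C18=C19, C20=C21, C22–C23; C26=C27, C28–C29, C30=C31, C32–C33.
- Enabling feature: C11 is the unsubstituted CH end of the E-trisubstituted C10=C11 alkene (an alkenyl iodide from alkyne carboalumination). C12 is a methyl-bearing CH between CH2 groups with no β-heteroatom (a configurationally stable secondary boronate). The lactone ring can therefore be closed there by a stereoretentive C(sp2)–C(sp3) Suzuki–Miyaura macrocyclisation.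
- Forward: acid 10 (steps 1–7) and iodide 26 (steps 8–18) are made separately. The C12–C25 chain is grown linearly (steps 19–33), joined to 26 at C25–C26 (step 34) and esterified with 10 (step 35). The only macrocycle is closed last at C11–C12 (step 37), before desilylation.
- Stereochemistry: the three syn methoxy-carbinol pairs (C6/C7, C16/C17, C32/C33) come from (Z)-γ-methoxyallyl-diisopinocampheylboranes, C22/C23 from a Z-crotylborane, C29 from an allylborane, C30/C31 from asymmetric epoxidation, C24 from (S)-trityl glycidyl ether and C25 from Felkin–Anh addition. C12 comes from a sparteine-controlled 1,2-metallate homologation and is carried through the ring closure with retention.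

Key step: step 37

Remark: reagents given only by name and SMILES (ylides, phosphonate, silyl triflate, pinacolborane, ethyl 2,4,6-triisopropylbenzoate, (−)-sparteine, both antipodes of B-methoxydiisopinocampheylborane, (−)-B-allyldiisopinocampheylborane) are taken as commercial. Locants C1–C36 in descriptive names are those of the target chain (C1 lactone carbonyl, C25 lactone-oxygen carbon, C36 side-chain methyl), and "as in target" means the spatial arrangement shown in the SMILES. TES = triethylsilyl, PMB = 4-methoxybenzyl, Ipc = isopinocampheyl, Bpin = pinacol boronate.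

**Part 1: acid C1–C11**

Step 1
Reactants: 1 prop-2-yn-1-ol
Product: 3 (E)-3-iodo-2-methylprop-2-en-1-ol, via alkenylalane 2 (not isolated)
Conditions: Me3Al, Cp2ZrCl2 (0.25 equiv), CH2Cl2, 0 °C to rt; then I2, THF, −30 °C; aq. K2CO3
Reagents that add atoms: trimethylaluminium C[Al](C)C; iodine II
Why: Zirconium-catalysed carboalumination (Negishi) adds Me and Al syn across the alkyne with Al on the terminal carbon, and iodinolysis of the C–Al bond with retention should give only the E iodide.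

Step 2
Reactants: 3 (E)-3-iodo-2-methylprop-2-en-1-ol
Product: 4 (E)-3-iodo-2-methylprop-2-enal
Conditions: MnO2, CH2Cl2, rt
Reagents that add atoms: none
Why: Allylic oxidation with MnO2 stops at the enal and leaves the C–I bond and the alkene geometry untouched.

Step 3
Reactants: 4 (E)-3-iodo-2-methylprop-2-enal
Product: 5 (2E,4E)-5-iodo-4-methylpenta-2,4-dienal
Conditions: Ph3P=CHCHO, toluene, 80 °C
Reagents that add atoms: (triphenylphosphoranylidene)acetaldehyde O=CC=P(c1ccccc1)(c1ccccc1)c1ccccc1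
Why: Wittig olefination with the stabilised formyl ylide should give the E enal while the trisubstituted iodoalkene stays inert.

Step 4
Reactants: 5 (2E,4E)-5-iodo-4-methylpenta-2,4-dienal
Product: 7 (3R,4R,5E,7E)-8-iodo-3-methoxy-7-methylocta-1,5,7-trien-4-ol, via borinate 6 (not isolated)
Conditions: allyl methyl ether, s-BuLi, THF, −78 °C; (−)-Ipc2BOMe; BF3·OEt2; then 5, −78 °C; NaOH, H2O2, rt
Reagents that add atoms: allyl methyl ether COCC=C
Why: Brown alkoxyallylboration through a chair Zimmerman–Traxler transition state, in which the Z γ-methoxyallyl unit gives the syn methoxy-carbinol pair and the (+)-α-pinene-derived ligands select the aldehyde face that sets C6 and C7 as R,R, with 1,2-addition to the dienal expected.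

Step 5
Reactants: 7 (3R,4R,5E,7E)-8-iodo-3-methoxy-7-methylocta-1,5,7-trien-4-ol
Product: 8 triethylsilyl ether of 7
Conditions: TESOTf, 2,6-lutidine, CH2Cl2, −78 °C
Reagents that add atoms: triethylsilyl triflate CC[Si](CC)(CC)OS(=O)(=O)C(F)(F)F
Why: Silylation of the secondary allylic alcohol is fast at low temperature and creates no stereocentre.

Step 6
Reactants: 8 triethylsilyl ether of 7
Product: 9 (2E,4R,5R,6E,8E)-9-iodo-4-methoxy-8-methyl-5-(triethylsilyloxy)nona-2,6,8-trienal
Conditions: (E)-crotonaldehyde (5 equiv), second-generation Hoveyda–Grubbs catalyst RuCl2(=CH-C6H4-2-Oi-Pr)(H2IMes) (5 mol %), CH2Cl2, 40 °C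
Reagents that add atoms: (E)-crotonaldehyde C/C=C/C=O
Why: Olefin cross-metathesis of the monosubstituted alkene with an electron-poor partner should give the E enal, because the internal, hindered iododiene is a poor metathesis substrate and its E C8=C9 bond forbids ring closure.

Step 7
Reactants: 9 (2E,4R,5R,6E,8E)-9-iodo-4-methoxy-8-methyl-5-(triethylsilyloxy)nona-2,6,8-trienal
Product: 10 (2E,4E,6R,7R,8E,10E)-11-iodo-6-methoxy-10-methyl-7-(triethylsilyloxy)undeca-2,4,8,10-tetraenoic acid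
Conditions: (EtO)2P(O)CH2CO2H, LiN(SiMe3)2 (2.1 equiv), THF, −78 °C to rt; aq. NaH2PO4
Reagents that add atoms: diethylphosphonoacetic acid CCOP(=O)(CC(=O)O)OCC
Why: Horner–Wadsworth–Emmons reaction of the phosphonoacetate dianion should give the 2E acid directly and avoids an ester hydrolysis on the base-sensitive dienoate.

**Part 2: side-chain iodide C26–C36**

Step 8
Reactants: 11 butanal
Product: 13 (3S,4S)-3-methoxyhept-1-en-4-ol, via borinate 12 (not isolated)
Conditions: allyl methyl ether, s-BuLi, THF, −78 °C; (+)-Ipc2BOMe; BF3·OEt2; then 11, −78 °C; NaOH, H2O2, rt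
Reagents that add atoms: allyl methyl ether COCC=C
Why: The same Brown alkoxyallylboration with the antipodal ((−)-α-pinene-derived) reagent sets C33 (carbinol) and C32 (methoxy) syn with the opposite absolute sense needed in the side chain.

Step 9
Reactants: 13 (3S,4S)-3-methoxyhept-1-en-4-ol
Product: 14 triethylsilyl ether of 13
Conditions: TESOTf, 2,6-lutidine, CH2Cl2, −78 °C
Reagents that add atoms: triethylsilyl triflate CC[Si](CC)(CC)OS(=O)(=O)C(F)(F)F
Why: Standard silylation of a secondary alcohol, no stereocentre affected.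

Step 10
Reactants: 14 triethylsilyl ether of 13
Product: 16 (2R,3S)-2-methoxy-3-(triethylsilyloxy)hexanal, via ozonide 15 (not isolated)
Conditions: O3, CH2Cl2, −78 °C; then PPh3, −78 °C to rt
Reagents that add atoms: ozone [O-][O+]=O
Why: Ozonolysis of the only alkene with reductive work-up gives the α-methoxy aldehyde without base and hence without epimerisation.

Step 11
Reactants: 16 (2R,3S)-2-methoxy-3-(triethylsilyloxy)hexanal
Product: 17 ethyl (2E,4S,5S)-4-methoxy-2-methyl-5-(triethylsilyloxy)oct-2-enoate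
Conditions: Ph3P=C(Me)CO2Et, CH2Cl2, rt
Reagents that add atoms: ethyl 2-(triphenylphosphoranylidene)propanoate CCOC(=O)C(C)=P(c1ccccc1)(c1ccccc1)c1ccccc1
Why: Wittig reaction with the stabilised α-methyl ylide should give the E trisubstituted enoate (methyl cis to C32) under neutral conditions that do not epimerise the aldehyde.

Step 12
Reactants: 17 ethyl (2E,4S,5S)-4-methoxy-2-methyl-5-(triethylsilyloxy)oct-2-enoate
Product: 18 (2E,4S,5S)-4-methoxy-2-methyl-5-(triethylsilyloxy)oct-2-en-1-ol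
Conditions: i-Bu2AlH, CH2Cl2, −78 °C; aq. potassium sodium tartrate
Reagents that add atoms: none
Why: 1,2-Reduction of the enoate with the aluminium hydride gives the allylic alcohol and leaves silyl ether and stereocentres untouched.

Step 13
Reactants: 18 (2E,4S,5S)-4-methoxy-2-methyl-5-(triethylsilyloxy)oct-2-en-1-ol
Product: 19 [(2R,3R)-3-[(1S,2S)-1-methoxy-2-(triethylsilyloxy)pentyl]-2-methyloxiran-2-yl]methanol
Conditions: Ti(Oi-Pr)4 (cat.), D-(−)-diisopropyl tartrate (cat.), t-BuOOH, 4 Å MS, CH2Cl2, −20 °C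
Reagents that add atoms: tert-butyl hydroperoxide CC(C)(C)OO
Why: Sharpless asymmetric epoxidation, in which the titanium D-(−)-tartrate complex delivers oxygen to the alkene face that gives the (2R,3R) epoxide (C30, C31), with reagent control overriding the C32 methoxy group.

Step 14
Reactants: 19 [(2R,3R)-3-[(1S,2S)-1-methoxy-2-(triethylsilyloxy)pentyl]-2-methyloxiran-2-yl]methanol
Product: 20 (2S,3R)-3-[(1S,2S)-1-methoxy-2-(triethylsilyloxy)pentyl]-2-methyloxirane-2-carbaldehyde
Conditions: Dess–Martin periodinane, NaHCO3, CH2Cl2, 0 °C to rt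
Reagents that add atoms: none
Why: Buffered Dess–Martin oxidation gives the epoxy aldehyde, whose α-carbon is quaternary and cannot epimerise.

Step 15
Reactants: 20 (2S,3R)-3-[(1S,2S)-1-methoxy-2-(triethylsilyloxy)pentyl]-2-methyloxirane-2-carbaldehyde
Product: 22 (1S)-1-[(2R,3R)-3-[(1S,2S)-1-methoxy-2-(triethylsilyloxy)pentyl]-2-methyloxiran-2-yl]but-3-en-1-ol, via borinate 21 (not isolated)
Conditions: (−)-B-allyldiisopinocampheylborane, Et2O, −78 °C; then NaOH, H2O2, 0 °C to rt
Reagents that add atoms: (−)-B-allyldiisopinocampheylborane C=CCB([C@@H]1C[C@@H]2C[C@H]([C@H]1C)C2(C)C)[C@@H]1C[C@@H]2C[C@H]([C@H]1C)C2(C)C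
Why: Brown allylboration, whose reagent-controlled chair transition state should set C29 as S, threo to the epoxide, a relation that hydroxyl-directed epoxidation would not give.

Step 16
Reactants: 22 the C29 homoallylic alcohol
Product: 23 triethylsilyl ether of 22
Conditions: TESOTf, 2,6-lutidine, CH2Cl2, −78 °C
Reagents that add atoms: triethylsilyl triflate CC[Si](CC)(CC)OS(=O)(=O)C(F)(F)F
Why: Standard silylation, with the epoxide stable to the buffered triflate at low temperature.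

Step 17
Reactants: 23 triethylsilyl ether of 22
Product: 25 C27 aldehyde of the side chain (C27–C36, 29,33-bis-TES, epoxide intact), via ozonide 24 (not isolated)
Conditions: O3, CH2Cl2, −78 °C; then PPh3, −78 °C to rt
Reagents that add atoms: ozone [O-][O+]=O
Why: Ozonolysis of the only alkene gives the β-silyloxy aldehyde without touching the epoxide or the silyl ethers.

Step 18
Reactants: 25 C27 aldehyde of the side chain
Product: 26 side-chain (E)-alkenyl iodide C26–C36 (29,33-bis-TES)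
Conditions: CrCl2, CHI3, THF/dioxane, 0 °C to rt
Reagents that add atoms: iodoform IC(I)I
Why: Takai olefination through a geminal dichromium reagent gives the E alkenyl iodide with high selectivity, and the epoxide and silyl ethers tolerate CrCl2.

**Part 3: boronate C12–C25 and union with the side chain**

Step 19
Reactants: 27 (S)-trityl glycidyl ether
Product: 29 (S)-2-methoxy-1-[(4-methoxybenzyl)oxy]-3-(trityloxy)propane, via sodium alkoxide 28 (not isolated)
Conditions: 4-MeOC6H4CH2OH, NaH, DMF, 60 °C; then MeI, 0 °C to rt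
Reagents that add atoms: 4-methoxybenzyl alcohol COc1ccc(CO)cc1; iodomethane CI
Why: The alkoxide opens the terminal epoxide at its CH2 carbon (SN2), so the C24 stereocentre is untouched, and the secondary alkoxide formed is methylated in the same flask (Williamson etherification).

Step 20
Reactants: 29 (S)-2-methoxy-1-[(4-methoxybenzyl)oxy]-3-(trityloxy)propane
Product: 30 (R)-2-methoxy-3-[(4-methoxybenzyl)oxy]propan-1-ol
Conditions: p-TsOH·H2O (cat.), MeOH/CH2Cl2, 0 °C to rt
Reagents that add atoms: none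
Why: Acid-catalysed solvolysis of the trityl ether (SN1 at the trityl carbon) leaves the PMB ether and the stereocentre intact.

Step 21
Reactants: 30 (R)-2-methoxy-3-[(4-methoxybenzyl)oxy]propan-1-ol
Product: 31 (S)-2-methoxy-3-[(4-methoxybenzyl)oxy]propanal
Conditions: Dess–Martin periodinane, NaHCO3, CH2Cl2, 0 °C
Reagents that add atoms: none
Why: Dess–Martin oxidation gives the α-methoxy aldehyde under non-epimerising conditions.

Step 22
Reactants: 31 (S)-2-methoxy-3-[(4-methoxybenzyl)oxy]propanal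
Product: 33 (2S,3S,4R)-2-methoxy-1-[(4-methoxybenzyl)oxy]-4-methylhex-5-en-3-ol, via borinate 32 (not isolated)
Conditions: cis-2-butene, KOt-Bu, n-BuLi, THF, −78 to −45 °C; (−)-Ipc2BOMe, −78 °C; BF3·OEt2; then 31, −78 °C; NaOH, H2O2
Reagents that add atoms: cis-2-butene C/C=C\C
Why: Brown crotylboration, in which the Z crotyl group gives the 22,23-syn pair through a chair transition state and the (+)-α-pinene-derived ligands set C23 as S, syn to the C24 methoxy group, by reagent control.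

Step 23
Reactants: 33 (2S,3S,4R)-2-methoxy-1-[(4-methoxybenzyl)oxy]-4-methylhex-5-en-3-ol
Product: 34 triethylsilyl ether of 33
Conditions: TESOTf, 2,6-lutidine, CH2Cl2, −78 °C
Reagents that add atoms: triethylsilyl triflate CC[Si](CC)(CC)OS(=O)(=O)C(F)(F)F
Why: The triflate silylates the hindered secondary alcohol cleanly, no stereocentre affected.

Step 24
Reactants: 34 triethylsilyl ether of 33
Product: 36 (2S,3S,4S)-4-methoxy-5-[(4-methoxybenzyl)oxy]-2-methyl-3-(triethylsilyloxy)pentanal, via diol 35 (not isolated)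
Conditions: OsO4 (cat.), NaIO4, 2,6-lutidine, dioxane/H2O, rt
Reagents that add atoms: osmium tetroxide O=[Os](=O)(=O)=O; sodium periodate [Na+].[O-]I(=O)(=O)=O
Why: Johnson–Lemieux oxidative cleavage of the only alkene gives the α-methyl aldehyde, with 2,6-lutidine suppressing epimerisation and over-oxidation and the PMB ether spared.

Step 25
Reactants: 36 (2S,3S,4S)-4-methoxy-5-[(4-methoxybenzyl)oxy]-2-methyl-3-(triethylsilyloxy)pentanal
Product: 37 (2E,4R,5S,6S)-6-methoxy-7-[(4-methoxybenzyl)oxy]-2,4-dimethyl-5-(triethylsilyloxy)hept-2-enal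
Conditions: Ph3P=C(Me)CHO, toluene, 90 °C
Reagents that add atoms: 2-(triphenylphosphoranylidene)propanal CC(C=O)=P(c1ccccc1)(c1ccccc1)c1ccccc1
Why: Wittig reaction with the stabilised α-methyl formyl ylide should give the E trisubstituted enal (C20=C21) without base-induced epimerisation at C22.

Step 26
Reactants: 37 (2E,4R,5S,6S)-6-methoxy-7-[(4-methoxybenzyl)oxy]-2,4-dimethyl-5-(triethylsilyloxy)hept-2-enal
Product: 38 (2E,4E,6R,7S,8S)-8-methoxy-9-[(4-methoxybenzyl)oxy]-4,6-dimethyl-7-(triethylsilyloxy)nona-2,4-dienal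
Conditions: Ph3P=CHCHO, toluene, 90 °C
Reagents that add atoms: (triphenylphosphoranylidene)acetaldehyde O=CC=P(c1ccccc1)(c1ccccc1)c1ccccc1
Why: A second Wittig homologation with the formyl ylide should give the E,E dienal (C18=C19).

Step 27
Reactants: 38 (2E,4E,6R,7S,8S)-8-methoxy-9-[(4-methoxybenzyl)oxy]-4,6-dimethyl-7-(triethylsilyloxy)nona-2,4-dienal
Product: 40 C14–C25 dienol (terminal C14=C15 alkene, 16-OMe, 17-OH, 23-OTES, 24-OMe, 25-OPMB; C16, C17, C22–C24 as in target), via borinate 39 (not isolated)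
Conditions: allyl methyl ether, s-BuLi, THF, −78 °C; (−)-Ipc2BOMe; BF3·OEt2; then 38, −78 °C; NaOH, H2O2, rt
Reagents that add atoms: allyl methyl ether COCC=C
Why: Brown alkoxyallylboration as in step 4 with the same antipode sets C16 (OMe) and C17 (OH) syn and R,R by reagent control through the chair transition state.

Step 28
Reactants: 40 C14–C25 dienol
Product: 41 17-triethylsilyl ether of 40
Conditions: TESOTf, 2,6-lutidine, CH2Cl2, −78 °C
Reagents that add atoms: triethylsilyl triflate CC[Si](CC)(CC)OS(=O)(=O)C(F)(F)F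
Why: Standard silylation of the allylic alcohol, no stereocentre affected.

Step 29
Reactants: 41 17-triethylsilyl ether of 40
Product: 42 C14 pinacol boronate (C14–C25, 17,23-bis-TES, 25-OPMB)
Conditions: [Ir(cod)Cl]2 (cat.), bis(diphenylphosphino)methane (cat.), pinacolborane, CH2Cl2, rt
Reagents that add atoms: pinacolborane CC1(C)OBOC1(C)C
Why: Iridium-catalysed hydroboration with pinacolborane is anti-Markovnikov and selective for monosubstituted alkenes, so the primary C14 boronate should form without touching the internal diene.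

Step 30
Reactants: 42 C14 pinacol boronate
Product: 44 C13 pinacol boronate (C13–C25), via chloromethyl boronate complex 43 (not isolated)
Conditions: BrCH2Cl, n-BuLi, THF, −78 °C to rt
Reagents that add atoms: bromochloromethane ClCBr
Why: Matteson homologation, in which (chloromethyl)lithium adds to boron and 1,2-migration of the alkyl group with loss of chloride inserts C13.

Step 31
Reactants: 44 C13 pinacol boronate
Product: 46 (12R) C12 pinacol boronate (C12–C25, 17,23-bis-TES, 25-OPMB), via boronate complex 45 (not isolated)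
Conditions: ethyl 2,4,6-triisopropylbenzoate, s-BuLi, (−)-sparteine, Et2O, −78 °C; then 44, −78 °C; then 35 °C
Reagents that add atoms: ethyl 2,4,6-triisopropylbenzoate CCOC(=O)c1c(C(C)C)cc(C(C)C)cc1C(C)C
Why: Lithiation–borylation (1,2-metallate homologation), in which the sparteine-complexed (S)-lithiated benzoate is borylated with retention and the alkyl group migrates with inversion, sets the methyl-bearing C12 boronate as R under reagent control.

Step 32
Reactants: 46 (12R) C12 pinacol boronate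
Product: 47 C25 primary alcohol (PMB removed)
Conditions: DDQ, CH2Cl2/pH 7 buffer, 0 °C
Reagents that add atoms: none
Why: Oxidative PMB cleavage (benzylic hydride abstraction, then hydrolysis) frees the primary alcohol, while silyl ethers, diene and alkyl boronate should survive the buffered conditions.

Step 33
Reactants: 47 C25 primary alcohol
Product: 48 C25 aldehyde (C12–C25, 12-Bpin, 17,23-bis-TES)
Conditions: Dess–Martin periodinane, NaHCO3, CH2Cl2, 0 °C
Reagents that add atoms: none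
Why: Dess–Martin oxidation gives the α-methoxy aldehyde without epimerisation and leaves the boronate untouched.

Step 34
Reactants: 48 C25 aldehyde; 26 side-chain (E)-alkenyl iodide
Product: 50 C12–C36 alcohol (25-OH free, 12-Bpin, 17,23,29,33-tetrakis-TES; all centres as in target), via alkenylchromium 49 (not isolated)
Conditions: CrCl2, NiCl2 (cat.), DMSO, rt
Reagents that add atoms: none
Why: Nozaki–Hiyama–Kishi coupling, in which the alkenylchromium species adds only to the aldehyde with retention of alkene geometry, and Felkin–Anh attack anti to the C24 methoxy group should set C25 (24,25-anti) and leave its hydroxyl as the only free OH.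

**Part 4: ring closure and deprotection**

Step 35
Reactants: 10 C1–C11 acid; 50 C12–C36 alcohol
Product: 52 seco ester (O25 acylated by C1; C11 alkenyl iodide, C12 Bpin, pentakis-TES), via mixed anhydride 51 (not isolated)
Conditions: 2-methyl-6-nitrobenzoic anhydride, DMAP, Et3N, CH2Cl2, rt
Reagents that add atoms: none
Why: Shiina esterification (mixed-anhydride activation, DMAP acyl transfer) acylates the single free hydroxyl under mild conditions that should not isomerise the dienoate.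

Step 36
Reactants: 52 seco ester
Product: 53 seco ester with free C12 boronic acid
Conditions: NaIO4, NH4OAc, acetone/THF/H2O, rt
Reagents that add atoms: water O
Why: Periodate cleaves the pinacol ligand and releases the secondary boronic acid needed for transmetalation, with C12 unaffected and no 1,2-diol elsewhere in the molecule.

Step 37
Reactants: 53 seco ester with free C12 boronic acid
Product: 54 pentakis-TES macrolide (26-membered lactone, all centres as in target)
Conditions: Pd[P(o-tol)3]2 (20 mol %), Ag2O (3 equiv), THF, 65 °C, slow addition of 53 to 1 mM final concentration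
Reagents that add atoms: none
Why: Proposed new method: zerovalent palladium inserts into the C11–I bond with retention of the C10=C11 geometry, Ag2O turns the Pd–I into a Pd–O species that takes up the C12 boronic acid in a closed, four-centred (front-side) transmetalation, and C–C reductive elimination from the alkenyl(sec-alkyl)palladium must outrun β-hydride elimination. The closest known reaction types are the stereoretentive Suzuki–Miyaura coupling of unactivated secondary alkylboronic acids with aryl halides under Pd/P(o-tol)3/Ag2O and the B-alkyl Suzuki macrocyclisation of primary alkylboranes with alkenyl iodides; a ring-closing coupling of a secondary alkylboron with an alkenyl iodide has not been shown. The 26-membered lactone ring is closed end to end at C11/C12 by reductive elimination from a 27-membered palladacycle. No centre is made from a prochiral atom: C12 enters as the (R)-boronic acid and its configuration is carried into the ring with retention, controlled by the closed transmetalation that the bulky phosphine enforces. The step needs ring closure over oligomerisation (high dilution, slow addition), retention over inversion and no chain-walking (bulky monodentate phosphine, silver oxide instead of free hydroxide), and reaction only at the one C(sp2)–I bond. The substrate offers a single iodide and a single boron, no free OH, and an ester, epoxide and silyl ethers that tolerate the near-neutral silver oxide conditions.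

Step 38
Reactants: 54 pentakis-TES macrolide
Product: 55 target macrolide CNP0253553.3
Conditions: HF·pyridine, pyridine, THF, 0 °C to rt
Reagents that add atoms: none
Why: Buffered fluoride desilylation removes all five TES ethers while the epoxide, the dienoate lactone and the dienes should survive, no stereocentre being touched.

**Compound list**

1 | prop-2-yn-1-ol | C#CCO | starting material
2 | alkenylalane, dimethylaluminium (E)-3-(dimethylalumanyl)-2-methylprop-2-en-1-olate | C[Al](C)OC/C(C)=C/[Al](C)C | intermediate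
3 | (E)-3-iodo-2-methylprop-2-en-1-ol | OC/C(C)=C/I | intermediate
4 | (E)-3-iodo-2-methylprop-2-enal | O=C/C(C)=C/I | intermediate
5 | (2E,4E)-5-iodo-4-methylpenta-2,4-dienal | O=C/C=C/C(C)=C/I | intermediate
6 | diisopinocampheylborinate of 7 (Ipc from (+)-α-pinene) | C=C[C@@H](OC)[C@H](OB([C@@H]1C[C@@H]2C[C@H]([C@H]1C)C2(C)C)[C@@H]1C[C@@H]2C[C@H]([C@H]1C)C2(C)C)/C=C/C(C)=C/I | intermediate
7 | (3R,4R,5E,7E)-8-iodo-3-methoxy-7-methylocta-1,5,7-trien-4-ol | C=C[C@@H](OC)[C@H](O)/C=C/C(C)=C/I | intermediate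
8 | triethylsilyl ether of 7 | C=C[C@@H](OC)[C@H](O[Si](CC)(CC)CC)/C=C/C(C)=C/I | intermediate
9 | (2E,4R,5R,6E,8E)-9-iodo-4-methoxy-8-methyl-5-(triethylsilyloxy)nona-2,6,8-trienal | O=C/C=C/[C@@H](OC)[C@H](O[Si](CC)(CC)CC)/C=C/C(C)=C/I | intermediate
10 | (2E,4E,6R,7R,8E,10E)-11-iodo-6-methoxy-10-methyl-7-(triethylsilyloxy)undeca-2,4,8,10-tetraenoic acid | OC(=O)/C=C/C=C/[C@@H](OC)[C@H](O[Si](CC)(CC)CC)/C=C/C(C)=C/I | intermediate
11 | butanal | CCCC=O | starting material
12 | diisopinocampheylborinate of 13 (Ipc from (−)-α-pinene) | CCC[C@H](OB([C@H]1C[C@H]2C[C@@H]([C@@H]1C)C2(C)C)[C@H]1C[C@H]2C[C@@H]([C@@H]1C)C2(C)C)[C@@H](OC)C=C | intermediate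
13 | (3S,4S)-3-methoxyhept-1-en-4-ol | CCC[C@H](O)[C@@H](OC)C=C | intermediate
14 | triethylsilyl ether of 13 | CCC[C@H](O[Si](CC)(CC)CC)[C@@H](OC)C=C | intermediate
15 | ozonide of 14 (1,2,4-trioxolane at the former vinyl group) | CCC[C@H](O[Si](CC)(CC)CC)[C@@H](OC)C1OCOO1 | intermediate
16 | (2R,3S)-2-methoxy-3-(triethylsilyloxy)hexanal | CCC[C@H](O[Si](CC)(CC)CC)[C@@H](OC)C=O | intermediate
17 | ethyl (2E,4S,5S)-4-methoxy-2-methyl-5-(triethylsilyloxy)oct-2-enoate | CCC[C@H](O[Si](CC)(CC)CC)[C@@H](OC)/C=C(\C)C(=O)OCC | intermediate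
18 | (2E,4S,5S)-4-methoxy-2-methyl-5-(triethylsilyloxy)oct-2-en-1-ol | CCC[C@H](O[Si](CC)(CC)CC)[C@@H](OC)/C=C(\C)CO | intermediate
19 | [(2R,3R)-3-[(1S,2S)-1-methoxy-2-(triethylsilyloxy)pentyl]-2-methyloxiran-2-yl]methanol | CCC[C@H](O[Si](CC)(CC)CC)[C@@H](OC)[C@H]1O[C@]1(C)CO | intermediate
20 | (2S,3R)-3-[(1S,2S)-1-methoxy-2-(triethylsilyloxy)pentyl]-2-methyloxirane-2-carbaldehyde | CCC[C@H](O[Si](CC)(CC)CC)[C@@H](OC)[C@H]1O[C@]1(C)C=O | intermediate
21 | diisopinocampheylborinate of 22 (Ipc from (+)-α-pinene) | CCC[C@H](O[Si](CC)(CC)CC)[C@@H](OC)[C@H]1O[C@]1(C)[C@@H](OB([C@@H]2C[C@@H]3C[C@H]([C@H]2C)C3(C)C)[C@@H]2C[C@@H]3C[C@H]([C@H]2C)C3(C)C)CC=C | intermediate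
22 | (1S)-1-[(2R,3R)-3-[(1S,2S)-1-methoxy-2-(triethylsilyloxy)pentyl]-2-methyloxiran-2-yl]but-3-en-1-ol | CCC[C@H](O[Si](CC)(CC)CC)[C@@H](OC)[C@H]1O[C@]1(C)[C@@H](O)CC=C | intermediate
23 | triethylsilyl ether of 22 (29,33-bis-TES) | CCC[C@H](O[Si](CC)(CC)CC)[C@@H](OC)[C@H]1O[C@]1(C)[C@@H](O[Si](CC)(CC)CC)CC=C | intermediate
24 | ozonide of 23 | CCC[C@H](O[Si](CC)(CC)CC)[C@@H](OC)[C@H]1O[C@]1(C)[C@@H](O[Si](CC)(CC)CC)CC1OCOO1 | intermediate
25 | C27 aldehyde of the side chain (C27–C36, 29,33-bis-TES, 30,31-epoxide, 32-OMe) | CCC[C@H](O[Si](CC)(CC)CC)[C@@H](OC)[C@H]1O[C@]1(C)[C@@H](O[Si](CC)(CC)CC)CC=O | intermediate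
26 | side-chain (E)-alkenyl iodide C26–C36 (29,33-bis-TES) | CCC[C@H](O[Si](CC)(CC)CC)[C@@H](OC)[C@H]1O[C@]1(C)[C@@H](O[Si](CC)(CC)CC)C/C=C/I | intermediate
27 | (S)-trityl glycidyl ether, (S)-2-[(trityloxy)methyl]oxirane | c1ccc(cc1)C(c1ccccc1)(c1ccccc1)OC[C@@H]1CO1 | starting material
28 | sodium (S)-1-[(4-methoxybenzyl)oxy]-3-(trityloxy)propan-2-olate | c1ccc(cc1)C(c1ccccc1)(c1ccccc1)OC[C@@H]([O-])COCc1ccc(OC)cc1.[Na+] | intermediate
29 | (S)-2-methoxy-1-[(4-methoxybenzyl)oxy]-3-(trityloxy)propane | c1ccc(cc1)C(c1ccccc1)(c1ccccc1)OC[C@@H](OC)COCc1ccc(OC)cc1 | intermediate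
30 | (R)-2-methoxy-3-[(4-methoxybenzyl)oxy]propan-1-ol | OC[C@@H](OC)COCc1ccc(OC)cc1 | intermediate
31 | (S)-2-methoxy-3-[(4-methoxybenzyl)oxy]propanal | O=C[C@@H](OC)COCc1ccc(OC)cc1 | intermediate
32 | diisopinocampheylborinate of 33 (Ipc from (+)-α-pinene) | C=C[C@@H](C)[C@H](OB([C@@H]1C[C@@H]2C[C@H]([C@H]1C)C2(C)C)[C@@H]1C[C@@H]2C[C@H]([C@H]1C)C2(C)C)[C@@H](OC)COCc1ccc(OC)cc1 | intermediate
33 | (2S,3S,4R)-2-methoxy-1-[(4-methoxybenzyl)oxy]-4-methylhex-5-en-3-ol | C=C[C@@H](C)[C@H](O)[C@@H](OC)COCc1ccc(OC)cc1 | intermediate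
34 | triethylsilyl ether of 33 | C=C[C@@H](C)[C@H](O[Si](CC)(CC)CC)[C@@H](OC)COCc1ccc(OC)cc1 | intermediate
35 | 5,6-diol from 34 (carbinol centre at C5 of the hexane chain undefined) | OCC(O)[C@@H](C)[C@H](O[Si](CC)(CC)CC)[C@@H](OC)COCc1ccc(OC)cc1 | intermediate
36 | (2S,3S,4S)-4-methoxy-5-[(4-methoxybenzyl)oxy]-2-methyl-3-(triethylsilyloxy)pentanal | O=C[C@@H](C)[C@H](O[Si](CC)(CC)CC)[C@@H](OC)COCc1ccc(OC)cc1 | intermediate
37 | (2E,4R,5S,6S)-6-methoxy-7-[(4-methoxybenzyl)oxy]-2,4-dimethyl-5-(triethylsilyloxy)hept-2-enal | O=C/C(C)=C/[C@@H](C)[C@H](O[Si](CC)(CC)CC)[C@@H](OC)COCc1ccc(OC)cc1 | intermediate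
38 | (2E,4E,6R,7S,8S)-8-methoxy-9-[(4-methoxybenzyl)oxy]-4,6-dimethyl-7-(triethylsilyloxy)nona-2,4-dienal | O=C/C=C/C(C)=C/[C@@H](C)[C@H](O[Si](CC)(CC)CC)[C@@H](OC)COCc1ccc(OC)cc1 | intermediate
39 | diisopinocampheylborinate of 40 (Ipc from (+)-α-pinene) | C=C[C@@H](OC)[C@H](OB([C@@H]1C[C@@H]2C[C@H]([C@H]1C)C2(C)C)[C@@H]1C[C@@H]2C[C@H]([C@H]1C)C2(C)C)/C=C/C(C)=C/[C@@H](C)[C@H](O[Si](CC)(CC)CC)[C@@H](OC)COCc1ccc(OC)cc1 | intermediate
40 | C14–C25 dienol (C14=C15 alkene, 16-OMe, 17-OH, 23-OTES, 24-OMe, 25-OPMB) | C=C[C@@H](OC)[C@H](O)/C=C/C(C)=C/[C@@H](C)[C@H](O[Si](CC)(CC)CC)[C@@H](OC)COCc1ccc(OC)cc1 | intermediate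
41 | 17-triethylsilyl ether of 40 | C=C[C@@H](OC)[C@H](O[Si](CC)(CC)CC)/C=C/C(C)=C/[C@@H](C)[C@H](O[Si](CC)(CC)CC)[C@@H](OC)COCc1ccc(OC)cc1 | intermediate
42 | C14 pinacol boronate (C14–C25, 17,23-bis-TES, 25-OPMB) | CC1(C)OB(OC1(C)C)CC[C@@H](OC)[C@H](O[Si](CC)(CC)CC)/C=C/C(C)=C/[C@@H](C)[C@H](O[Si](CC)(CC)CC)[C@@H](OC)COCc1ccc(OC)cc1 | intermediate
43 | lithium (chloromethyl)boronate complex of 42 | [Li+].ClC[B-]1(OC(C)(C)C(C)(C)O1)CC[C@@H](OC)[C@H](O[Si](CC)(CC)CC)/C=C/C(C)=C/[C@@H](C)[C@H](O[Si](CC)(CC)CC)[C@@H](OC)COCc1ccc(OC)cc1 | intermediate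
44 | C13 pinacol boronate (C13–C25, 17,23-bis-TES, 25-OPMB) | CC1(C)OB(OC1(C)C)CCC[C@@H](OC)[C@H](O[Si](CC)(CC)CC)/C=C/C(C)=C/[C@@H](C)[C@H](O[Si](CC)(CC)CC)[C@@H](OC)COCc1ccc(OC)cc1 | intermediate
45 | lithium boronate complex of 44 with the (S)-1-(2,4,6-triisopropylbenzoyloxy)ethyl group on boron | [Li+].C[C@@H](OC(=O)c1c(C(C)C)cc(C(C)C)cc1C(C)C)[B-]1(OC(C)(C)C(C)(C)O1)CCC[C@@H](OC)[C@H](O[Si](CC)(CC)CC)/C=C/C(C)=C/[C@@H](C)[C@H](O[Si](CC)(CC)CC)[C@@H](OC)COCc1ccc(OC)cc1 | intermediate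
46 | (12R) C12 pinacol boronate (C12–C25, 17,23-bis-TES, 25-OPMB) | CC1(C)OB(OC1(C)C)[C@H](C)CCC[C@@H](OC)[C@H](O[Si](CC)(CC)CC)/C=C/C(C)=C/[C@@H](C)[C@H](O[Si](CC)(CC)CC)[C@@H](OC)COCc1ccc(OC)cc1 | intermediate
47 | C25 primary alcohol (C12–C25, 12-Bpin, 17,23-bis-TES) | CC1(C)OB(OC1(C)C)[C@H](C)CCC[C@@H](OC)[C@H](O[Si](CC)(CC)CC)/C=C/C(C)=C/[C@@H](C)[C@H](O[Si](CC)(CC)CC)[C@@H](OC)CO | intermediate
48 | C25 aldehyde (C12–C25, 12-Bpin, 17,23-bis-TES) | CC1(C)OB(OC1(C)C)[C@H](C)CCC[C@@H](OC)[C@H](O[Si](CC)(CC)CC)/C=C/C(C)=C/[C@@H](C)[C@H](O[Si](CC)(CC)CC)[C@@H](OC)C=O | intermediate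
49 | alkenylchromium dichloride from 26 (trivalent chromium at C26) | CCC[C@H](O[Si](CC)(CC)CC)[C@@H](OC)[C@H]1O[C@]1(C)[C@@H](O[Si](CC)(CC)CC)C/C=C/[Cr](Cl)Cl | intermediate
50 | C12–C36 alcohol (25-OH, 12-Bpin, 17,23,29,33-tetrakis-TES) | CCC[C@H](O[Si](CC)(CC)CC)[C@@H](OC)[C@H]1O[C@]1(C)[C@@H](O[Si](CC)(CC)CC)C/C=C/[C@H](O)[C@H](OC)[C@@H](O[Si](CC)(CC)CC)[C@H](C)/C=C(C)/C=C/[C@@H](O[Si](CC)(CC)CC)[C@H](OC)CCC[C@@H](C)B1OC(C)(C)C(C)(C)O1 | intermediate
51 | mixed anhydride of 10 with 2-methyl-6-nitrobenzoic acid | Cc1cccc([N+](=O)[O-])c1C(=O)OC(=O)/C=C/C=C/[C@@H](OC)[C@H](O[Si](CC)(CC)CC)/C=C/C(C)=C/I | intermediate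
52 | seco ester (C1–O25 ester, C11 iodide, C12 Bpin, 7,17,23,29,33-pentakis-TES) | CCC[C@H](O[Si](CC)(CC)CC)[C@@H](OC)[C@H]1O[C@]1(C)[C@@H](O[Si](CC)(CC)CC)C/C=C/[C@H](OC(=O)/C=C/C=C/[C@@H](OC)[C@H](O[Si](CC)(CC)CC)/C=C/C(C)=C/I)[C@H](OC)[C@@H](O[Si](CC)(CC)CC)[C@H](C)/C=C(C)/C=C/[C@@H](O[Si](CC)(CC)CC)[C@H](OC)CCC[C@@H](C)B1OC(C)(C)C(C)(C)O1 | intermediate
53 | seco ester with free C12 boronic acid | CCC[C@H](O[Si](CC)(CC)CC)[C@@H](OC)[C@H]1O[C@]1(C)[C@@H](O[Si](CC)(CC)CC)C/C=C/[C@H](OC(=O)/C=C/C=C/[C@@H](OC)[C@H](O[Si](CC)(CC)CC)/C=C/C(C)=C/I)[C@H](OC)[C@@H](O[Si](CC)(CC)CC)[C@H](C)/C=C(C)/C=C/[C@@H](O[Si](CC)(CC)CC)[C@H](OC)CCC[C@@H](C)B(O)O | intermediate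
54 | 7,17,23,29,33-pentakis(triethylsilyl) ether of the target macrolide | CCC[C@H](O[Si](CC)(CC)CC)[C@@H](OC)[C@H]1O[C@]1(C)[C@@H](O[Si](CC)(CC)CC)C/C=C/[C@@H]1OC(=O)/C=C/C=C/[C@@H](OC)[C@H](O[Si](CC)(CC)CC)/C=C/C(C)=C/[C@H](C)CCC[C@@H](OC)[C@H](O[Si](CC)(CC)CC)/C=C/C(C)=C/[C@@H](C)[C@H](O[Si](CC)(CC)CC)[C@H]1OC | intermediate
55 | target macrolide CNP0253553.3 (6R,7R,12R,16R,17R,22R,23S,24R,25S,29S,30R,31R,32R,33S; 2E,4E,8E,10E,18E,20E,26E) | CCC[C@H](O)[C@@H](OC)[C@H]1O[C@]1(C)[C@@H](O)C/C=C/[C@@H]1OC(=O)/C=C/C=C/[C@@H](OC)[C@H](O)/C=C/C(C)=C/[C@H](C)CCC[C@@H](OC)[C@H](O)/C=C/C(C)=C/[C@@H](C)[C@H](O)[C@H]1OC | target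

**Step count and risks**

Total: 38 steps. Longest linear sequence: 20 steps (27 to 55, steps 19–38).

Most likely to fail:

1. Step 37 (Proposed new method). Transmetalation of the secondary boronic acid may be so slow at high dilution that protodeboronation, β-hydride elimination with chain-walking or oligomerisation outrun ring closure, or stereochemical fidelity at C12 may be partly lost. Fallback, from 46 and 8, returning at 54: iodide 8 is lithiated (t-BuLi, Et2O, −78 °C) to alkenyllithium F1, which adds to boronic ester 46 to give boronate complex F2. PhSeCl (THF/CF3CH2OH, −78 °C) triggers 1,2-migration of C12 with retention to the β-selanyl boronic ester F3, and mCPBA with syn-elimination gives triene F4 with 10E geometry and 12R configuration (Zweifel-type olefination, syn-elimination variant, known for enantioenriched secondary boronic esters). DDQ and then Dess–Martin oxidation give alcohol F5 and aldehyde F6. The Nozaki–Hiyama–Kishi coupling with 26 gives alcohol F7. Acylation with (2E)-penta-2,4-dienoyl chloride and pyridine gives ester F8. Ring-closing metathesis of its two terminal alkenes (second-generation Hoveyda–Grubbs catalyst RuCl2(=CH-C6H4-2-Oi-Pr)(H2IMes), high dilution) forms C4=C5 and gives 54. The ring closure is thus moved from C11–C12 to the dienoate.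

2. Step 34. Facial selectivity at C25 may be poor, because Felkin–Anh control by a single α-methoxy group in a chromium addition is only moderate. Fallback, from the C25-epimeric mixture of 50, returning at 50: Dess–Martin periodinane/NaHCO3 oxidises both epimers to enone F9. Chelation-controlled 1,2-reduction with Zn(BH4)2 (Et2O, −30 °C; zinc bridges the ketone and the C24 methoxy oxygen, hydride comes from the less hindered face) should give the 24,25-anti alcohol 50. C25 is then set by ketone reduction instead of by C–C bond formation.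

3. Step 29. The iridium hydride may also add to the conjugated diene or isomerise the allylic ether, eroding chemoselectivity. Fallback, from 41, returning at 42: hydroboration with 9-BBN (THF, 0 °C to rt) gives the alkylborane F10. Oxidation with NaBO3·4H2O gives primary alcohol F11. I2, PPh3 and imidazole give iodide F12. Copper-catalysed borylation (CuI (cat.), PPh3, LiOMe, bis(pinacolato)diboron, DMF, rt) gives 42. The C–B bond is then made by substitution instead of by catalytic hydroboration.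

**Further compounds**

F1 | step 37 | alkenyllithium from 8 | C=C[C@@H](OC)[C@H](O[Si](CC)(CC)CC)/C=C/C(C)=C/[Li]
F2 | step 37 | lithium alkenyl boronate complex of 46 | [Li+].C=C[C@@H](OC)[C@H](O[Si](CC)(CC)CC)/C=C/C(C)=C/[B-]1(OC(C)(C)C(C)(C)O1)[C@H](C)CCC[C@@H](OC)[C@H](O[Si](CC)(CC)CC)/C=C/C(C)=C/[C@@H](C)[C@H](O[Si](CC)(CC)CC)[C@@H](OC)COCc1ccc(OC)cc1
F3 | step 37 | β-(phenylselanyl) boronic ester (C10 and C11 centres set by anti addition, either face) | C=C[C@@H](OC)[C@H](O[Si](CC)(CC)CC)/C=C/C(C)([Se]c1ccccc1)C(B1OC(C)(C)C(C)(C)O1)[C@H](C)CCC[C@@H](OC)[C@H](O[Si](CC)(CC)CC)/C=C/C(C)=C/[C@@H](C)[C@H](O[Si](CC)(CC)CC)[C@@H](OC)COCc1ccc(OC)cc1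
F4 | step 37 | C4–C25 triene-diene (C11–C12 joined, 7,17,23-tris-TES, 25-OPMB) | C=C[C@@H](OC)[C@H](O[Si](CC)(CC)CC)/C=C/C(C)=C/[C@H](C)CCC[C@@H](OC)[C@H](O[Si](CC)(CC)CC)/C=C/C(C)=C/[C@@H](C)[C@H](O[Si](CC)(CC)CC)[C@@H](OC)COCc1ccc(OC)cc1
F5 | step 37 | C25 primary alcohol from F4 | C=C[C@@H](OC)[C@H](O[Si](CC)(CC)CC)/C=C/C(C)=C/[C@H](C)CCC[C@@H](OC)[C@H](O[Si](CC)(CC)CC)/C=C/C(C)=C/[C@@H](C)[C@H](O[Si](CC)(CC)CC)[C@@H](OC)CO
F6 | step 37 | C25 aldehyde from F5 | C=C[C@@H](OC)[C@H](O[Si](CC)(CC)CC)/C=C/C(C)=C/[C@H](C)CCC[C@@H](OC)[C@H](O[Si](CC)(CC)CC)/C=C/C(C)=C/[C@@H](C)[C@H](O[Si](CC)(CC)CC)[C@@H](OC)C=O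
F7 | step 37 | C4–C36 alcohol (25-OH, pentakis-TES, terminal C4=C5 alkene) | CCC[C@H](O[Si](CC)(CC)CC)[C@@H](OC)[C@H]1O[C@]1(C)[C@@H](O[Si](CC)(CC)CC)C/C=C/[C@H](O)[C@H](OC)[C@@H](O[Si](CC)(CC)CC)[C@H](C)/C=C(C)/C=C/[C@@H](O[Si](CC)(CC)CC)[C@H](OC)CCC[C@@H](C)/C=C(C)/C=C/[C@@H](O[Si](CC)(CC)CC)[C@H](OC)C=C
F8 | step 37 | (2E)-penta-2,4-dienoate ester of F7 | CCC[C@H](O[Si](CC)(CC)CC)[C@@H](OC)[C@H]1O[C@]1(C)[C@@H](O[Si](CC)(CC)CC)C/C=C/[C@H](OC(=O)/C=C/C=C)[C@H](OC)[C@@H](O[Si](CC)(CC)CC)[C@H](C)/C=C(C)/C=C/[C@@H](O[Si](CC)(CC)CC)[C@H](OC)CCC[C@@H](C)/C=C(C)/C=C/[C@@H](O[Si](CC)(CC)CC)[C@H](OC)C=C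
F9 | step 34 | C25 enone from 50 | CCC[C@H](O[Si](CC)(CC)CC)[C@@H](OC)[C@H]1O[C@]1(C)[C@@H](O[Si](CC)(CC)CC)C/C=C/C(=O)[C@H](OC)[C@@H](O[Si](CC)(CC)CC)[C@H](C)/C=C(C)/C=C/[C@@H](O[Si](CC)(CC)CC)[C@H](OC)CCC[C@@H](C)B1OC(C)(C)C(C)(C)O1
F10 | step 29 | B-alkyl-9-borabicyclo[3.3.1]nonane from 41 (boron at C14) | C1CCC2CCCC1B2CC[C@@H](OC)[C@H](O[Si](CC)(CC)CC)/C=C/C(C)=C/[C@@H](C)[C@H](O[Si](CC)(CC)CC)[C@@H](OC)COCc1ccc(OC)cc1
F11 | step 29 | C14 primary alcohol | OCC[C@@H](OC)[C@H](O[Si](CC)(CC)CC)/C=C/C(C)=C/[C@@H](C)[C@H](O[Si](CC)(CC)CC)[C@@H](OC)COCc1ccc(OC)cc1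
F12 | step 29 | C14 primary iodide | ICC[C@@H](OC)[C@H](O[Si](CC)(CC)CC)/C=C/C(C)=C/[C@@H](C)[C@H](O[Si](CC)(CC)CC)[C@@H](OC)COCc1ccc(OC)cc1
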